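**Conventions.** Ring carbons keep the germacrane numbers of the target throughout: C10 carries the ester carbon C14, then C1, C2, C3, C4 (methyl C15), C5, C6 (lactone oxygen), C7 (lactone carbon C11), C8, C9. "β" is the ring face that carries O9 and the 4,5-epoxide oxygen in the target 31; "α" is the face of O6, C11 and O8.

## The problem

Compound 31 is a germacrane-type sesquiterpene lactone built on a ten-membered carbocycle. The C10=C1 acrylate and the 4,5-epoxide both have their ring bonds cis, and an α-methylene γ-lactone is cis-fused at C6/C7. Six contiguous ring stereocentres run from C4 to C9 (4R,5S,6R,7R,8S,9S), and a seventh sits in the (S)-2-methyloxirane-2-carboxylate on O8. Because the centres are contiguous, one reagent-controlled centre can be relayed: C9 can direct C8 and C7 across a neighbouring alkene, the five-membered lactone forces C6 cis to C7, and the fused lactone then screens one face of a C4=C5 alkene. The difficulty lies in the medium ring (no cheap cyclisation, transannular reactions, uncertain conformations) and in the labile groups. The exo-methylene lactone is a Michael acceptor, both epoxides are acid-sensitive, the C9 acetate is an allylic acetate flanked by an acrylate, and three different esters exclude hard bases and hydrides late in the route. The enabling feature is topological: the ten ring carbons plus C14 are the periphery of 1-naphthoic acid, and C4 and C9, which face each other across the ring and are both oxygenated in 31, are the arene's two ring-fusion carbons. Cleaving the C4=C9 double bond of the Birch-reduced naphthoate 4 therefore delivers the ring, both oxygens and two Z alkenes in one operation, with no ring closure.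

## Retrosynthesis

**C11=C13.** The exo-methylene is removed first, back to the α-phosphono lactone 30, so that the most electrophilic group of 31 appears last by Horner–Wadsworth–Emmons reaction with formaldehyde. Enolate methylenation of a plain lactone would need a strong base that the acetate, the glycidate and the acrylate do not survive.

**Epoxide and acyl groups.** The 4,5-epoxide of 30 is taken back to the Z alkene 29. A peracid adds both C–O bonds syn and should approach anti to the fused lactone; the alternative, displacement at C5 by a C4 alkoxide, would need a C5 leaving group next to a C4 ketone that ejects the C6 acyloxy group on enolisation. The acetate and the glycidate are then removed in turn (29, 28, 27) to alcohol 22 and acid 25. Acid 25 comes from 2-methylprop-2-en-1-ol 23 through epoxy alcohol 24, so its stereocentre is set independently by a Sharpless epoxidation.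

**Lactone C–O bond and C15.** Lactone 21 is opened to hydroxy ester 20 and oxidised back to enone 19. Enone 19 is the transposition product of tertiary allylic alcohol 18, which arises from methyl addition to enone 17. A single methyl addition thus places C15 and moves the oxygen from C4 to C6, and no enolate is ever formed at C5. The forward steps need only 1,2-addition, a [3,3] chromate shift and a hydride delivered anti to the C7 side chain.

**C7–C11.** The bond between C7 and the phosphonoacetate carbon of 17 is cut to vinyl epoxide 14 and triethyl phosphonoacetate 15. Palladium-catalysed allylic alkylation substitutes with net retention, so C11 ends cis to O8; direct SN2 opening of any epoxide would give the trans pair. A Michael addition to a C9 enone is the obvious neighbour, but it fails because the adjacent β-keto ester is deprotonated first. The precursor 14 has three stereocentres fewer and carries only one controlling centre, C9.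

**Vinyl epoxide to keto ester.** Epoxide 14 comes from dienone 13 by peracid attack on the distal alkene, anti to the C9 silyl ether. Dienone 13 comes from β,γ-enone 11 by dehydrogenation through its dienol ether 12. This makes the C4 ketone, not the C9 ketone, the activating group for C5–C8, which is the direction in which the diketone reacts naturally.

**C9 and the acrylate.** Silyl ether 11 is traced through alcohol 10 and the bridged ketals 9 and 8 to diketone 6. Only the β-keto ester ketone of 6 is hydrogenated, which sets C9 absolutely (7) and distinguishes the two ketones. The resulting alcohol masks the C4 ketone as a transannular ketal, inside which the C1=C2 alkene can be moved into conjugation without competition from the C4 ketone and with the cis geometry enforced by a seven-membered ring.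

**The ring.** Diketone 6 is reconnected across C4 and C9 to the tetrasubstituted alkene of methyl 1,4,5,8-tetrahydronaphthalene-1-carboxylate 4. This cut removes the medium ring from the problem. The forward reaction has to distinguish a tetrasubstituted alkene from two disubstituted ones, which ozone does by electron demand.

**The arene.** Ester 4 is the twofold Birch reduction product of 1-naphthoic acid 1 (through acids 2 and 3), so all eleven skeletal carbons are bought in one commodity arene.

## Roads not taken

**Alternative 1:** The cut is the C7–C11 bond of the lactone. A rhodium carbenoid generated with Rh2(OAc)4 from a diazophosphonoacetate on O6 inserts into the C7–H bond and gives the cis-fused α-phosphono lactone A1. Its merits are real: the lactone is annulated in one step on an unfunctionalised C7 methylene, the five-membered transition state guarantees the cis fusion, and the phosphonate is already the handle for the final methylenation. In this respect it is better than the chosen plan, which spends steps 9 to 14 on C7, C8 and C6. Its weak points are that the complete ten-membered ring, with C4, C5, C6, C8 and C9 set and both acyl groups and the acrylate in place, must exist beforehand, so it does not address ring construction at all. The C7–H bond is also deactivated by the neighbouring acyloxy-bearing C8, while C5–H offers a competing five-membered insertion, and the epoxide and ester oxygens can intercept the carbenoid as ylides. The chosen plan sets against it a four-step entry to the ring and C7–C11 formation by a polar reaction whose regiochemistry is dictated by a ketone.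

**Alternative 2:** The cut is the C5–C6 ring bond. Boron trifluoride activates a C5 aldehyde, a 2-silyloxyfuran attacks through C6, and the ring closes to the butenolide A2 with a new C5 hydroxyl. This road is convergent, takes its absolute configuration from acyclic fragments made by established asymmetric reactions, creates C5 and C6 together, and avoids the near-symmetric diketone that the chosen plan has to differentiate; in these respects it is as good or better. Against it stand the entropic and transannular cost of closing a ten-membered ring by an intermolecular-type aldol (high dilution, oligomers), and a diastereoselectivity at C5/C6 that depends on the folding of a long chain and cannot be predicted. A2 also still needs butenolide reduction to set C7, adjustment of C14 from a silyl ether to the ester, and inversion at C5 to make the epoxide. The chosen plan answers with a ring formed by bond scission, where no cyclisation can fail, and with Z alkenes whose geometry is fixed by six- and seven-membered rings.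

**Alternative 3:** The cuts are C9–C10 and C1–C2. A pyrrolidine enamine of an eight-membered ketone adds methyl propiolate in a stepwise [2+2], and the fused cyclobutene opens to the ring-enlarged dienamine ester A3. The attraction is that C10, C1 and the ester arrive in one step at the correct position, by ring expansion instead of cyclisation, on a substrate whose ring B stereocentres could be set in a better-behaved eight-membered ring; in stereocontrol of C6–C8 it could well beat the chosen plan. Its weak points are specific to this target: A3 carries an E C1=C2 alkene and an enamine at C9, whereas 31 needs a cis C10=C1 acrylate and saturated C2, so a hydrolysis, a selective reduction and a re-conjugation follow. The enamine must also form toward C2 and not C8, and an enantiopure, heavily substituted cyclooctenone has to be made first. The chosen plan gets C14 for free from the naphthoate, has both C4 and C9 oxygenated from the start and never passes through an E alkene.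

Key step: step 4

**Assumption:** the facial sense of RuCl2[(R)-BINAP] is taken from simple β-keto esters, with C10 in the role of the ester-bearing carbon; if it proved opposite, the (S)-ligand would be used.

## Route

Step 1
Reactants: 1 1-naphthoic acid
Product: 2 1,4-dihydronaphthalene-1-carboxylic acid (racemic)
Conditions: Li, NH3(l), THF, −78 °C; NH4Cl
Reagents that add atoms: none
Why: Birch reduction; the carboxylate-bearing ring takes up the electrons and the dianion is protonated at C1 and C4, and the NH4Cl quench prevents base-mediated conjugation.

Step 2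
Reactants: 2 1,4-dihydronaphthalene-1-carboxylic acid
Product: 3 1,4,5,8-tetrahydronaphthalene-1-carboxylic acid (racemic)
Conditions: Li (excess), NH3(l), t-BuOH, THF, −33 °C; NH4Cl
Reagents that add atoms: none
Why: second Birch reduction, now of the o-dialkylbenzene ring, which gives the 1,4-diene that keeps the tetrasubstituted alkene between the two alkylated carbons; tert-butanol buffers LiNH2 so that C1–H is not isomerised.

Step 3
Reactants: 3 1,4,5,8-tetrahydronaphthalene-1-carboxylic acid
Product: 4 methyl 1,4,5,8-tetrahydronaphthalene-1-carboxylate (racemic)
Conditions: MeI, KHCO3, DMF, rt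
Reagents that add atoms: iodomethane, CI
Why: SN2 O-alkylation of the carboxylate under nearly neutral conditions avoids double-bond migration and aromatisation of the skipped triene.

Step 4
Reactants: 4 methyl 1,4,5,8-tetrahydronaphthalene-1-carboxylate
Product: 6 methyl (4Z,9Z)-2,7-dioxocyclodeca-4,9-diene-1-carboxylate (C10 epimerisable), via transannular ozonide 5 (not isolated)
Conditions: O3 (about 1 equiv, Sudan Red 7B end point), CH2Cl2, −78 °C; then Me2S, −78 °C to rt
Reagents that add atoms: ozone, O=[O+][O-]
Why: Ozone adds as a 1,3-dipole to the tetrasubstituted ring-fusion alkene, and the primary ozonide fragments to a ketone and a carbonyl oxide held in the same ring, which recombine to the bicyclic ozonide 5; dimethyl sulfide reduces its O–O bond to give the two ketones at C4 and C9. The closest known reaction type is the ozonolysis of Birch-derived octalins and isotetralins to cyclodecane-1,6-diones. The ten-membered ring is not closed but revealed, by scission of the bond shared by the two six-membered rings, so no cyclisation entropy or dilution is involved. No stereocentre is formed; C10 stays epimerisable through the β-keto ester enol. Both remaining alkenes keep the Z geometry imposed by the six-membered rings. The step needs chemoselectivity for the tetrasubstituted alkene over the two cis-disubstituted ones, which rests on the higher electron density of the fusion alkene toward the electrophilic oxidant and is enforced by titrating ozone against the indicator. The product is a doubly skipped diketone with an α-vinyl β-keto ester, so the work-up is neutral and cold and 6 is used at once to limit transannular aldol reaction and alkene migration.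

Step 5
Reactants: 6 methyl (4Z,9Z)-2,7-dioxocyclodeca-4,9-diene-1-carboxylate
Product: 8 methyl (1R)-6-methoxy-11-oxabicyclo[4.4.1]undeca-3,8-diene-2-carboxylate (O9–C4 bridged methyl ketal on the β face; C10 epimers), via hydroxy ketone 7 (not isolated)
Conditions: RuCl2[(R)-BINAP] (1 mol%), H2 (50 atm), MeOH, 50 °C; then CSA (cat.), 4 Å MS, MeOH, rt
Reagents that add atoms: methanol, CO
Why: Noyori asymmetric hydrogenation reduces only the ketone that chelates ruthenium through the ester, leaving the C4 ketone and the isolated alkenes alone, and the catalyst sets C9 (9R expected by analogy with simple β-keto esters); C10 epimers converge later when C10 becomes sp2. Acid then closes the 1,6-hydroxy ketone to the transannular methyl ketal, masking O9 and the C4 ketone in one operation.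

Step 6
Reactants: 8 methyl (1R)-6-methoxy-11-oxabicyclo[4.4.1]undeca-3,8-diene-2-carboxylate
Product: 9 methyl (1R)-6-methoxy-11-oxabicyclo[4.4.1]undeca-2,8-diene-2-carboxylate (C10=C1 conjugated)
Conditions: DBU (0.3 equiv), toluene, 60 °C
Reagents that add atoms: none
Why: base-mediated equilibration of a β,γ- to an α,β-unsaturated ester through the dienolate; with C4 masked the ester is the only activating group, and because the migrating alkene lies in a seven-membered ring of 8 the new trisubstituted alkene must have its ring bonds cis.

Step 7
Reactants: 9 methyl (1R)-6-methoxy-11-oxabicyclo[4.4.1]undeca-2,8-diene-2-carboxylate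
Product: 10 methyl (1E,7Z,10R)-10-hydroxy-5-oxocyclodeca-1,7-diene-1-carboxylate (9R in target numbering; in equilibrium with its hemiketal)
Conditions: aq. HCl (0.5 M), THF, 0 °C to rt
Reagents that add atoms: water, O
Why: acetal hydrolysis through the bridged oxocarbenium ion; dilute acid leaves the acrylate and the β,γ-unsaturated ketone in place.

Step 8
Reactants: 10 methyl (1E,7Z,10R)-10-hydroxy-5-oxocyclodeca-1,7-diene-1-carboxylate
Product: 11 methyl (1E,7Z,10R)-10-[(tert-butyldimethylsilyl)oxy]-5-oxocyclodeca-1,7-diene-1-carboxylate
Conditions: TBSCl, imidazole, DMF, rt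
Reagents that add atoms: tert-butyldimethylsilyl chloride, CC(C)(C)[Si](C)(C)Cl
Why: silylation of the secondary alcohol; the open hydroxy ketone is drained from the hemiketal equilibrium because the tertiary hemiketal hydroxyl does not react with the silyl chloride.

Step 9
Reactants: 11 methyl (1E,7Z,10R)-10-[(tert-butyldimethylsilyl)oxy]-5-oxocyclodeca-1,7-diene-1-carboxylate
Product: 13 methyl (1E,6Z,8Z,10R)-10-[(tert-butyldimethylsilyl)oxy]-5-oxocyclodeca-1,6,8-triene-1-carboxylate (C4 dienone), via silyl dienol ether 12 (not isolated)
Conditions: TMSOTf, Et3N, CH2Cl2, 0 °C; then Pd(OAc)2, MeCN, rt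
Reagents that add atoms: none
Why: soft enolisation goes toward the allylic C5 and gives the conjugated 2-silyloxy diene; Saegusa–Ito oxidation with divalent palladium then forms a π-allyl species and β-hydride elimination from C8 gives the linear dienone, the (Z,Z) isomer being the unstrained geometry for a conjugated diene in a ten-membered ring.

Step 10
Reactants: 13 methyl (1E,6Z,8Z,10R)-10-[(tert-butyldimethylsilyl)oxy]-5-oxocyclodeca-1,6,8-triene-1-carboxylate
Product: 14 7α,8α-epoxide of 13 (7S,8S,9S; cis-epoxide anti to the C9 silyl ether; C5=C6 Z)
Conditions: mCPBA, NaHCO3, CH2Cl2, 0 °C to rt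
Reagents that add atoms: mCPBA, OOC(=O)c1cccc(Cl)c1
Why: Prilezhaev epoxidation of a dienone takes place at the γ,δ alkene, which is more electron-rich than the α,β alkene and the acrylate; the peracid attacks anti to the bulky allylic silyl ether, so C9 controls the new centres C7 and C8.

Step 11
Reactants: 14 7α,8α-epoxide of 13; 15 triethyl phosphonoacetate
Product: 17 C4 enone with a 7α-[1-(diethoxyphosphoryl)-2-ethoxy-2-oxoethyl] group and 8α-triethylsilyloxy and 9β-TBS-oxy groups (C11 epimers), via C8 alcohol 16 (not isolated)
Conditions: Pd2(dba)3·CHCl3 (2.5 mol%), dppe, THF, rt; then TESOTf, 2,6-lutidine, −78 °C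
Reagents that add atoms: triethylsilyl trifluoromethanesulfonate, CC[Si](CC)(CC)OS(=O)(=O)C(F)(F)F
Why: Tsuji–Trost alkylation of a vinyl epoxide: zerovalent palladium ionises the allylic C7–O bond with inversion, the alkoxide deprotonates 15, and the soft carbanion attacks the π-allyl terminus remote from the ketone (C7) anti to the metal, so net retention places C11 cis to O8. Silylation in the same flask stops the free C8 alcohol from lactonising onto the new ester.

Step 12
Reactants: 17 C4 enone with the C7 phosphonoacetate side chain
Product: 18 C4 tertiary allylic alcohol (4-hydroxy-4-methyl; C5=C6 alkene; C4 and C11 epimers)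
Conditions: MeLi, CeCl3, THF, −78 °C
Reagents that add atoms: methyllithium, [Li]C
Why: organocerium 1,2-addition to an enone, weakly basic and unreactive toward the esters at −78 °C; one equivalent is spent on the acidic C11–H, whose anion is inert, and the C4 configuration is irrelevant because it is erased in step 13.

Step 13
Reactants: 18 C4 tertiary allylic alcohol
Product: 19 transposed enone (C6 ketone; C4(Me)=C5 alkene with ring bonds cis; 7α side chain; 8α-OTES; 9β-OTBS)
Conditions: [C5H5NH][CrO3Cl] (pyridinium chlorochromate), NaOAc, 4 Å MS, CH2Cl2, rt
Reagents that add atoms: none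
Why: Babler–Dauben oxidative transposition: the chromate ester of the tertiary allylic alcohol undergoes a [3,3] shift and the secondary chromate is oxidised to the ketone, moving the oxygen from C4 to C6 and creating the C4=C5 alkene; the ring-cis enone is expected as the more stable isomer, and the acetate buffer protects the silyl ethers.

Step 14
Reactants: 19 transposed enone
Product: 21 cis-fused α-diethylphosphono γ-lactone (6α-O and 7α-C; C4=C5 Z; 8α-OTES; 9β-OTBS; C11 epimers), via hydroxy ester 20 (not isolated)
Conditions: NaBH4, CeCl3·7H2O, MeOH, −78 °C; then PPTS, benzene, 50 °C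
Reagents that add atoms: none
Why: Luche 1,2-reduction; hydride should arrive from the β face, opposite the C7 side chain and O8, giving the 6α alcohol, and the cis γ-hydroxy ester then lactonises, the five-membered ring allowing only the cis fusion.

Step 15
Reactants: 21 cis-fused α-diethylphosphono γ-lactone
Product: 22 C8 alcohol (8α-OH; 9β-OTBS retained)
Conditions: PPTS, MeOH/CH2Cl2, 0 °C
Reagents that add atoms: none
Why: acid-catalysed methanolysis removes the secondary triethylsilyl ether while the bulkier tert-butyldimethylsilyl ether survives.

Step 16
Reactants: 23 2-methylprop-2-en-1-ol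
Product: 24 (R)-(2-methyloxiran-2-yl)methanol
Conditions: Ti(OiPr)4 (cat.), D-(−)-diisopropyl tartrate, t-BuOOH, 4 Å MS, CH2Cl2, −20 °C
Reagents that add atoms: tert-butyl hydroperoxide, CC(C)(C)OO
Why: Sharpless asymmetric epoxidation; by the standard facial rule the D-(−)-tartrate delivers oxygen to the face that gives the (R)-epoxy alcohol.

Step 17
Reactants: 24 (R)-(2-methyloxiran-2-yl)methanol
Product: 25 (S)-2-methyloxirane-2-carboxylic acid
Conditions: RuCl3·xH2O (cat.), NaIO4, CCl4/MeCN/H2O, rt
Reagents that add atoms: sodium periodate, [Na+].[O-]I(=O)(=O)=O; water, O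
Why: RuO4-mediated oxidation of a primary alcohol to the acid under neutral biphasic conditions that leave the epoxide intact; the descriptor changes from R to S only because the priorities change.

Step 18
Reactants: 25 (S)-2-methyloxirane-2-carboxylic acid; 22 C8 alcohol
Product: 27 C8 (S)-2-methyloxirane-2-carboxylate (9β-OTBS; α-phosphono lactone), via mixed anhydride 26 (not isolated)
Conditions: 2,4,6-trichlorobenzoyl chloride, Et3N, THF, rt; then 22, DMAP, toluene, rt
Reagents that add atoms: none
Why: Yamaguchi esterification acylates the hindered secondary alcohol through the mixed anhydride and DMAP; the acid has a quaternary α-carbon and cannot epimerise.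

Step 19
Reactants: 27 C8 (S)-2-methyloxirane-2-carboxylate
Product: 28 C9 alcohol (9β-OH)
Conditions: HF·pyridine, pyridine, THF, 0 °C
Reagents that add atoms: none
Why: fluoride-driven desilylation buffered with pyridine spares the esters, the electron-poor glycidate epoxide and the phosphonate.

Step 20
Reactants: 28 C9 alcohol
Product: 29 C9 acetate (9β-OAc; C4=C5 alkene; α-phosphono lactone)
Conditions: Ac2O, DMAP (cat.), pyridine, CH2Cl2, 0 °C
Reagents that add atoms: acetic anhydride, CC(=O)OC(C)=O
Why: DMAP-catalysed acetylation of the allylic alcohol; the hindered C8 ester is not expected to migrate under these mild conditions.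

Step 21
Reactants: 29 C9 acetate
Product: 30 4β,5β-epoxide (4R,5S; cis-epoxide; α-phosphono lactone)
Conditions: mCPBA, NaHCO3, CH2Cl2, 0 °C
Reagents that add atoms: mCPBA, OOC(=O)c1cccc(Cl)c1
Why: Prilezhaev epoxidation of the only electron-rich alkene (the acrylate is inert); syn addition to the Z alkene gives the cis-epoxide, and the peracid should approach the β face, away from the fused lactone at C6.

Step 22
Reactants: 30 4β,5β-epoxide
Product: 31 target compound CNP0274195.1
Conditions: K2CO3, aq. HCHO (37%), THF, 0 °C
Reagents that add atoms: formaldehyde, C=O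
Why: Horner–Wadsworth–Emmons olefination of the α-phosphono lactone with formaldehyde under mild carbonate base introduces the exo-methylene last, when no further step can add to it.

## Compound list

1 | 1-naphthoic acid | OC(=O)c1cccc2ccccc12 | starting material
2 | 1,4-dihydronaphthalene-1-carboxylic acid (racemic) | OC(=O)C1C=CCc2ccccc12 | intermediate
3 | 1,4,5,8-tetrahydronaphthalene-1-carboxylic acid (racemic) | OC(=O)C1C=CCC2=C1CC=CC2 | intermediate
4 | methyl 1,4,5,8-tetrahydronaphthalene-1-carboxylate (racemic) | COC(=O)C1C=CCC2=C1CC=CC2 | intermediate
5 | transannular ozonide of 4 (1,2,4-trioxolane bridging C4 and C9; not isolated) | COC(=O)C1/C=C\CC2(O3)OOC13C/C=C\C2 | intermediate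
6 | methyl (4Z,9Z)-2,7-dioxocyclodeca-4,9-diene-1-carboxylate (C10 epimerisable) | COC(=O)C1/C=C\CC(=O)C/C=C\CC1=O | intermediate
7 | methyl (2R,4Z,9Z)-2-hydroxy-7-oxocyclodeca-4,9-diene-1-carboxylate (9R in target numbering; C10 epimers; not isolated) | O[C@H]1C(C(=O)OC)/C=C\CC(=O)C/C=C\C1 | intermediate
8 | methyl (1R)-6-methoxy-11-oxabicyclo[4.4.1]undeca-3,8-diene-2-carboxylate (O9–C4 bridge on the β face; C10 epimers) | O1[C@H]2C(C(=O)OC)/C=C\C[C@]1(OC)C/C=C\C2 | intermediate
9 | methyl (1R)-6-methoxy-11-oxabicyclo[4.4.1]undeca-2,8-diene-2-carboxylate | O1[C@H]2/C(C(=O)OC)=C\CC[C@]1(OC)C/C=C\C2 | intermediate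
10 | methyl (1E,7Z,10R)-10-hydroxy-5-oxocyclodeca-1,7-diene-1-carboxylate | O[C@H]1/C(C(=O)OC)=C\CCC(=O)C/C=C\C1 | intermediate
11 | methyl (1E,7Z,10R)-10-[(tert-butyldimethylsilyl)oxy]-5-oxocyclodeca-1,7-diene-1-carboxylate | CC(C)(C)[Si](C)(C)O[C@H]1/C(C(=O)OC)=C\CCC(=O)C/C=C\C1 | intermediate
12 | C4 trimethylsilyl dienol ether of 11 (C4=C5–C6=C7; enol geometry undefined; not isolated) | CC(C)(C)[Si](C)(C)O[C@H]1/C(C(=O)OC)=C\CCC(O[Si](C)(C)C)=C/C=C\C1 | intermediate
13 | methyl (1E,6Z,8Z,10R)-10-[(tert-butyldimethylsilyl)oxy]-5-oxocyclodeca-1,6,8-triene-1-carboxylate | O=C1/C=C\C=C/[C@@H](O[Si](C)(C)C(C)(C)C)/C(C(=O)OC)=C\CC1 | intermediate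
14 | 7α,8α-epoxide of 13 (7S,8S,9S in target numbering) | CC(C)(C)[Si](C)(C)O[C@H]1/C(C(=O)OC)=C\CCC(=O)/C=C\[C@@H]2O[C@@H]21 | intermediate
15 | triethyl phosphonoacetate | CCOC(=O)CP(=O)(OCC)OCC | starting material
16 | C8 alcohol: C4 enone with 7α phosphonoacetate side chain, 8α-OH, 9β-OTBS (C11 epimers; C5=C6 drawn Z; not isolated) | CC(C)(C)[Si](C)(C)O[C@H]1/C(C(=O)OC)=C\CCC(=O)/C=C\[C@H](C(C(=O)OCC)P(=O)(OCC)OCC)[C@@H]1O | intermediate
17 | 8-O-triethylsilyl ether of 16 | CC(C)(C)[Si](C)(C)O[C@H]1/C(C(=O)OC)=C\CCC(=O)/C=C\[C@H](C(C(=O)OCC)P(=O)(OCC)OCC)[C@@H]1O[Si](CC)(CC)CC | intermediate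
18 | C4 tertiary allylic alcohol (C4 and C11 epimers) | CC(C)(C)[Si](C)(C)O[C@H]1/C(C(=O)OC)=C\CCC(C)(O)/C=C\[C@H](C(C(=O)OCC)P(=O)(OCC)OCC)[C@@H]1O[Si](CC)(CC)CC | intermediate
19 | transposed enone: C6 ketone, C4(Me)=C5 Z | CC(C)(C)[Si](C)(C)O[C@H]1/C(C(=O)OC)=C\CC/C(C)=C\C(=O)[C@H](C(C(=O)OCC)P(=O)(OCC)OCC)[C@@H]1O[Si](CC)(CC)CC | intermediate
20 | 6α-hydroxy ester (not isolated) | CC(C)(C)[Si](C)(C)O[C@H]1/C(C(=O)OC)=C\CC/C(C)=C\[C@H](O)[C@H](C(C(=O)OCC)P(=O)(OCC)OCC)[C@@H]1O[Si](CC)(CC)CC | intermediate
21 | cis-fused α-diethylphosphono γ-lactone, 8α-OTES, 9β-OTBS (C11 epimers) | CC(C)(C)[Si](C)(C)O[C@H]1/C(C(=O)OC)=C\CC/C(C)=C\[C@@H]2OC(=O)C(P(=O)(OCC)OCC)[C@@H]2[C@@H]1O[Si](CC)(CC)CC | intermediate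
22 | C8 alcohol of the phosphono lactone (8α-OH, 9β-OTBS) | CC(C)(C)[Si](C)(C)O[C@H]1/C(C(=O)OC)=C\CC/C(C)=C\[C@@H]2OC(=O)C(P(=O)(OCC)OCC)[C@@H]2[C@@H]1O | intermediate
23 | 2-methylprop-2-en-1-ol | CC(=C)CO | starting material
24 | (R)-(2-methyloxiran-2-yl)methanol | OC[C@]1(C)CO1 | intermediate
25 | (S)-2-methyloxirane-2-carboxylic acid | OC(=O)[C@]1(C)CO1 | intermediate
26 | mixed anhydride of 25 with 2,4,6-trichlorobenzoic acid (not isolated) | O=C(OC(=O)c1c(Cl)cc(Cl)cc1Cl)[C@]2(C)CO2 | intermediate
27 | C8 (S)-2-methyloxirane-2-carboxylate, 9β-OTBS | CC(C)(C)[Si](C)(C)O[C@H]1/C(C(=O)OC)=C\CC/C(C)=C\[C@@H]2OC(=O)C(P(=O)(OCC)OCC)[C@@H]2[C@@H]1OC(=O)[C@]3(C)CO3 | intermediate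
28 | C9 alcohol | O[C@H]1/C(C(=O)OC)=C\CC/C(C)=C\[C@@H]2OC(=O)C(P(=O)(OCC)OCC)[C@@H]2[C@@H]1OC(=O)[C@]3(C)CO3 | intermediate
29 | C9 acetate | CC(=O)O[C@H]1/C(C(=O)OC)=C\CC/C(C)=C\[C@@H]2OC(=O)C(P(=O)(OCC)OCC)[C@@H]2[C@@H]1OC(=O)[C@]3(C)CO3 | intermediate
30 | 4β,5β-epoxide (4R,5S), α-phosphono lactone | CC(=O)O[C@H]1/C(C(=O)OC)=C\CC[C@@]3(C)O[C@H]3[C@@H]2OC(=O)C(P(=O)(OCC)OCC)[C@@H]2[C@@H]1OC(=O)[C@]4(C)CO4 | intermediate
31 | CNP0274195.1 | C=C1C(=O)O[C@@H]2[C@H]1[C@H](OC(=O)[C@]1(C)CO1)[C@@H](OC(C)=O)/C(C(=O)OC)=C\CC[C@@]1(C)O[C@@H]21 | target

Total step count: 22. Longest linear sequence: 20 steps (steps 1–15 and 18–22); steps 16 and 17 make the acid fragment.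

## Least certain steps

**Step 4 (key step).** Over-oxidation of one of the disubstituted alkenes may compete once the fusion alkene is consumed. The product may also be lost by transannular aldol reaction between the 1,6-related carbonyl groups, or by migration of the C1=C2 alkene into conjugation with the β-keto ester. Fallback, from 4: buffered mCPBA epoxidises the tetrasubstituted alkene preferentially to the 4a,8a-epoxide F1, and periodic acid in aqueous THF opens and cleaves it to give diketone 6, where the route is rejoined.

**Step 6.** The ester dienolate may expel the bridging oxygen (β-elimination, opening the ketal to a C9=C10 diene), or the equilibrium may not lie far enough on the conjugated side. Fallback, from 8: aqueous acid returns hydroxy ketone 7, which is silylated to the C9 silyl ether F2 and ketalised with ethylene glycol to the dioxolane F3. DBU then equilibrates the monocyclic ester to the conjugated isomer F4, where the leaving group is a silyl ether, and mild acid hydrolysis of the dioxolane gives 11. The ring-cis geometry then rests on thermodynamic preference, no longer on a small ring.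

**Step 9.** Enolisation may go toward C3, and the new C7=C8 alkene may form with the ring bonds trans, which would invert the later C7/C8 relationship. Fallback, from 11: mCPBA epoxidises the only isolated alkene to the 6,7-epoxide F5, and DBU opens it by β-elimination from C5 to the γ-hydroxy enone F6. Mesylation gives F7, and base-induced elimination under equilibrating conditions leads to dienone 13.

**Step 11.** The carbanion may attack the other allyl terminus (C5), the π-allyl complex may lose its configuration before attack, or the free C8 alcohol may lactonise before it is silylated. Fallback, from 14: MgBr2·OEt2 opens the epoxide at the allylic C7 with inversion to the bromohydrin F8, which is silylated to F9. The sodium salt of 15 then displaces the allylic bromide with a second inversion, giving 17 without palladium.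

**Step 14.** Poor facial selectivity in the hydride addition would give the 6β alcohol, which cannot close to a cis lactone; C7 may also epimerise through the enol of 19. Fallback, from 19: the 6β-hydroxy ester F10 is isolated, its ethyl ester is saponified selectively with LiOH to the hydroxy acid F11, and Mitsunobu lactonisation (PPh3, DIAD) closes the ring with inversion at C6 to give 21, so both C6 epimers converge.

**Step 21.** The peracid may attack the α face or show poor facial selectivity, since the conformation of the Z alkene next to the lactone is not known. Fallback, from 29: NBS in aqueous DME forms the bromonium ion on the face the peracid prefers, and water opens it at the tertiary C4 from the opposite face to give the bromohydrin F12. K2CO3 then closes the epoxide on the face opposite to the original electrophilic attack, giving 30.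

## Further compounds

F1 | step 4 | methyl 4a,8a-epoxy-1,4,4a,5,8,8a-hexahydronaphthalene-1-carboxylate (racemic; epoxide face undefined) | COC(=O)C1C=CCC2(O3)CC=CCC123
F2 | step 6 | methyl (2R,4Z,9Z)-2-[(tert-butyldimethylsilyl)oxy]-7-oxocyclodeca-4,9-diene-1-carboxylate (C10 epimers) | CC(C)(C)[Si](C)(C)O[C@H]1C(C(=O)OC)/C=C\CC(=O)C/C=C\C1
F3 | step 6 | C4 ethylene ketal of F2 | CC(C)(C)[Si](C)(C)O[C@H]1C(C(=O)OC)/C=C\CC2(OCCO2)C/C=C\C1
F4 | step 6 | C4 ethylene ketal of 11 (C10=C1 conjugated) | CC(C)(C)[Si](C)(C)O[C@H]1/C(C(=O)OC)=C\CCC2(OCCO2)C/C=C\C1
F5 | step 9 | 6,7-epoxide of 11 (cis-epoxide; face undefined) | CC(C)(C)[Si](C)(C)O[C@H]1/C(C(=O)OC)=C\CCC(=O)CC2OC2C1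
F6 | step 9 | γ-hydroxy enone (C4 ketone, C5=C6, 7-OH; C7 epimers) | CC(C)(C)[Si](C)(C)O[C@H]1/C(C(=O)OC)=C\CCC(=O)/C=C\C(O)C1
F7 | step 9 | C7 mesylate of F6 | CC(C)(C)[Si](C)(C)O[C@H]1/C(C(=O)OC)=C\CCC(=O)/C=C\C(OS(C)(=O)=O)C1
F8 | step 11 | bromohydrin (7β-Br, 8α-OH, 9β-OTBS; C4 enone) | CC(C)(C)[Si](C)(C)O[C@H]1/C(C(=O)OC)=C\CCC(=O)/C=C\[C@@H](Br)[C@@H]1O
F9 | step 11 | 8-O-triethylsilyl ether of F8 | CC(C)(C)[Si](C)(C)O[C@H]1/C(C(=O)OC)=C\CCC(=O)/C=C\[C@@H](Br)[C@@H]1O[Si](CC)(CC)CC
F10 | step 14 | 6β-hydroxy ester (C6 epimer of 20) | CC(C)(C)[Si](C)(C)O[C@H]1/C(C(=O)OC)=C\CC/C(C)=C\[C@@H](O)[C@H](C(C(=O)OCC)P(=O)(OCC)OCC)[C@@H]1O[Si](CC)(CC)CC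
F11 | step 14 | 6β-hydroxy acid from F10 | CC(C)(C)[Si](C)(C)O[C@H]1/C(C(=O)OC)=C\CC/C(C)=C\[C@@H](O)[C@H](C(C(=O)O)P(=O)(OCC)OCC)[C@@H]1O[Si](CC)(CC)CC
F12 | step 21 | bromohydrin of 29 (4β-OH, 5α-Br) | CC(=O)O[C@H]1/C(C(=O)OC)=C\CC[C@@](C)(O)[C@H](Br)[C@@H]2OC(=O)C(P(=O)(OCC)OCC)[C@@H]2[C@@H]1OC(=O)[C@]4(C)CO4
A1 | alternative 1 | cis-fused α-phosphono γ-lactone with C5 mesylate and C4 triethylsilyl ether (C11 epimers) | CCOP(=O)(OCC)C1C(=O)O[C@@H]2[C@H]1[C@H](OC(=O)[C@]1(C)CO1)[C@@H](OC(C)=O)/C(C(=O)OC)=C\CC[C@@](C)(O[Si](CC)(CC)CC)[C@@H]2OS(C)(=O)=O
A2 | alternative 2 | ten-membered ring-fused butenolide with C5 hydroxyl | O=C1C=C2[C@@H]3OC(C)(C)O[C@H]3/C(CO[Si](C)(C)C(C)(C)C)=C\CC[C@@](C)(O[Si](CC)(CC)CC)[C@H](O)[C@@H]2O1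
A3 | alternative 3 | ten-membered dienamine ester (ring-cis C9=C10, E C1=C2) | C/C1=C/[C@H]2[C@H](C=C)[C@H](OC(C)(C)O2)/C(N3CCCC3)=C(/C(=O)OC)\C=C\C1
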